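**Retrosynthetic overview**
1. The route rests on the C8–C9 bond of the ten-membered oxecane ring (O, C3–C11; numbering: vinyl C1=C2, ether carbon C3, epoxide C6–C7, ring fusion C10–C11, CHBr C14, CMe2 C15). C8 is the allylic CH2 on C7 and C9 is the exocyclic CH2 on C10 of the bromocyclohexane ring A.
2. Oxirane ⇐ E-C6=C7 alkene (chiral dioxirane); C9–H ⇐ C9–SO2Ph; oxecane ⇐ C8–C9 closure by the C9 α-sulfonyl carbanion on the C8 allylic chloride.
3. Cyclisation precursor ⇐ di-tertiary ether C11–O–C3 from the ring A tertiary chloride and (R)-linalool (C3 bought, O–C3 never broken), then E-selective oxidation and chlorination at C8.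
4. Ring A ⇐ bromonium cyclisation of geranyl phenyl sulfone, which already carries the sulfone on C9, with the alkene mixture converged on the C11 chloride in the same operation.
5. Ring order: ring A (step 2), oxecane (step 6), oxirane (step 8).

Key step: step 6

Remark: the bromonium source is achiral, so ring A (4, 5 and 6) is racemic and is drawn as the antipode that is carried on. Step 3 joins it to enantiopure (R)-linalool; the ether formed from the other antipode is a diastereomer of 8, and it is assumed that it is removed by chromatography, so that 8 and all later compounds are single enantiomers.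

**Step 1**
Reactants: 1 geranyl bromide; 2 sodium benzenesulfinate
Product: 3 geranyl phenyl sulfone, {[(2E)-3,7-dimethylocta-2,6-dien-1-yl]sulfonyl}benzene
Conditions: DMF, 0 °C to rt
Reagents that add atoms: none
Why: SN2 S-alkylation of the sulfinate by a primary allylic bromide gives the sulfone with the E-alkene untouched (classical sulfone synthesis).

**Step 2**
Reactants: 3 geranyl phenyl sulfone
Product: 6 racemic tertiary chloride ({[(1R*,3S*)-3-bromo-6-chloro-2,2,6-trimethylcyclohexyl]methyl}sulfonyl)benzene as C11 epimers, via exocyclic alkene 4 (not isolated), via endocyclic alkene 5 (not isolated)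
Conditions: Et2SBr·SbCl5Br, MeNO2, −25 °C; aq. Na2SO3/NaHCO3 wash, solvent exchange; then HCl (Et2O), CH2Cl2, −78 to −40 °C on the crude alkene mixture
Reagents that add atoms: bromodiethylsulfonium bromopentachloroantimonate, CC[S+](Br)CC.Cl[Sb-](Cl)(Cl)(Cl)(Cl)Br; hydrogen chloride, Cl
Why: Bromonium-induced cation–olefin cyclisation followed by Markovnikov hydrochlorination: Br+ is taken up by the electron-rich C14=C15 alkene (C10=C11 is deactivated by the allylic sulfone), the chair closure of ring A puts Br on C14 and the C9 arm on C10 both equatorial and hence cis, the C11 cation loses a proton to give alkenes 4 and 5, and HCl at low temperature returns both to the same C11 cation, which collapses with chloride before proton loss towards C10 can touch that centre; the C11 configuration is irrelevant because C11 is ionised again in step 3.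

**Step 3**
Reactants: 6 tertiary chloride; 7 (R)-linalool
Product: 8 (3R,10S,11S,14S)-di-tertiary ether, phenyl {[(1S,3S,6S)-3-bromo-6-{[(3R)-3,7-dimethylocta-1,6-dien-3-yl]oxy}-2,2,6-trimethylcyclohexyl]methyl} sulfone
Conditions: AgOSO2CF3, 2,6-di-tert-butyl-4-methylpyridine, 7 (20 equiv, co-solvent), CH2Cl2, 4 Å molecular sieves, −40 to −10 °C, dark; chromatographic separation of the diastereomers
Reagents that add atoms: none
Why: Silver-assisted SN1 etherification: AgCl precipitation frees the C11 cation, which is captured by the hydroxyl of 7 in large excess while the hindered pyridine only takes up CF3SO3H; approach anti to the axial C15 methyl places the ether oxygen equatorial and trans to the C9 arm (11S with 10S), the O–C3 bond of 7 is never broken (3R kept), the ether of the ring A antipode is a diastereomer that is separated here, and alkenes 4 and 5 from competing proton loss can be returned to the HCl stage of step 2.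

**Step 4**
Reactants: 8 di-tertiary ether
Product: 9 (E)-allylic alcohol, 8 hydroxylated at C8 (C6=C7 E, CH2OH on C7)
Conditions: SeO2 (cat.), t-BuOOH, salicylic acid (cat.), CH2Cl2, 0 °C to rt, stopped before full conversion; recovered 8 recycled
Reagents that add atoms: tert-butyl hydroperoxide, CC(C)(C)OO; selenium dioxide, O=[Se]=O (catalytic oxygen carrier)
Why: SeO2/t-BuOOH allylic oxidation (ene reaction, then 2,3-sigmatropic shift) hydroxylates the E-methyl of the gem-dimethyl alkene, which becomes C8 with E geometry; the vinyl group has no allylic hydrogen and the sulfone, bromide and ether are inert.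

**Step 5**
Reactants: 9 allylic alcohol
Product: 10 (E)-allylic chloride, the cyclisation precursor (C8–Cl)
Conditions: CH3SO2Cl, LiCl, 2,4,6-collidine, DMF, 0 °C
Reagents that add atoms: lithium chloride, [Li+].[Cl-]
Why: Allylic chlorination through the mesylate, with chloride SN2 at the primary carbon and no allylic transposition, in a collidine-buffered medium that spares the acid-labile tertiary allylic ether.

**Step 6**
Reactants: 10 allylic chloride
Product: 11 9-phenylsulfonyl E-oxecene, trans-fused to ring A (C9 epimers)
Conditions: KN(SiMe3)2 (1.5 equiv), THF, 0.002 M, 10 added by syringe pump over 8 h, −20 °C to rt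
Reagents that add atoms: none
Why: The amide removes a proton from C9, the only sp3 C–H α to the sulfone, and the soft carbanion displaces the primary allylic chloride at C8 in an SN2 step that forms C8–C9. This is a macrocyclising alkylation of an α-sulfonyl carbanion with an allylic halide, a reaction type established for ten- to fourteen-membered carbocycles of germacrane and cembrane terpenoids. The oxecane closes in the 10-exo-tet mode, with the chloride leaving outside the ring and the E geometry of C6=C7 untouched. C9 becomes a stereocentre, but both epimers converge in step 7, so no element of control is needed. Ring closure over oligomerisation is secured by high dilution and slow addition, and SN2 over SN2′ by the unhindered primary terminus (SN2′ at C6 would need an eight-membered ring and a more hindered carbon). C10, the carbon next to the carbanion, carries no leaving group and the ether oxygen is one carbon further away on C11, so β-elimination is excluded, and the equatorial neopentyl C14 bromide has no antiperiplanar hydrogen, so it is neither eliminated nor substituted.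

**Step 7**
Reactants: 11 macrocyclic sulfone
Product: 12 (3R,10S,11S,14S)-E-oxecene
Conditions: Na(Hg) (6%), Na2HPO4, MeOH/THF, −20 °C
Reagents that add atoms: none
Why: Reductive desulfonylation by electron transfer (the conditions of the Julia olefination) cleaves the C9–S bond at a buffered low temperature at which the secondary bromide and the alkenes are expected to persist, and both C9 epimers give the same CH2.

**Step 8**
Reactants: 12 E-oxecene
Product: 13 target, (3R,6S,7S,10S,11S,14S)-epoxide
Conditions: 1,2:4,5-di-O-isopropylidene-β-L-erythro-2,3-hexodiulo-2,6-pyranose (L-fructose-derived ketone of the Shi epoxidation, 0.3 equiv), KHSO5, K2CO3, n-Bu4NHSO4, MeCN/CH2(OMe)2/aq. Na2B4O7, 0 °C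
Reagents that add atoms: potassium peroxymonosulfate, [K+].[O-]S(=O)(=O)OO
Why: Shi epoxidation: the chiral dioxirane reacts with the electron-rich trisubstituted E-alkene much faster than with the vinyl group, and because the D-fructose-derived ketone gives R,R-type epoxides from E-alkenes, its enantiomer is chosen to deliver oxygen to the face that gives 6S,7S.

**Compound list**
1 | geranyl bromide | CC(C)=CCC/C(C)=C/CBr | starting material
2 | sodium benzenesulfinate | [Na+].[O-]S(=O)c1ccccc1 | starting material
3 | geranyl phenyl sulfone | CC(C)=CCC/C(C)=C/CS(=O)(=O)c1ccccc1 | intermediate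
4 | racemic ({[(1R*,3S*)-3-bromo-2,2-dimethyl-6-methylidenecyclohexyl]methyl}sulfonyl)benzene, not isolated (the enantiomer carried on is drawn) | O=S(=O)(c1ccccc1)C[C@H]1C(C)(C)[C@@H](Br)CCC1=C | intermediate
5 | racemic ({[(1R*,5S*)-5-bromo-2,6,6-trimethylcyclohex-2-en-1-yl]methyl}sulfonyl)benzene, not isolated (the enantiomer carried on is drawn) | O=S(=O)(c1ccccc1)C[C@H]1C(C)(C)[C@@H](Br)CC=C1C | intermediate
6 | racemic ({[(1R*,3S*)-3-bromo-6-chloro-2,2,6-trimethylcyclohexyl]methyl}sulfonyl)benzene, C11 epimers (the enantiomer carried on is drawn) | O=S(=O)(c1ccccc1)C[C@H]1C(C)(C)[C@@H](Br)CCC1(C)Cl | intermediate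
7 | (R)-linalool | C=C[C@](C)(O)CCC=C(C)C | starting material
8 | (3R,10S,11S,14S)-ether of ring A sulfone and (R)-linalool | O=S(=O)(c1ccccc1)C[C@H]2C(C)(C)[C@@H](Br)CC[C@]2(C)O[C@@](C)(C=C)CCC=C(C)C | intermediate
9 | (E)-allylic alcohol (C8–OH) | O=S(=O)(c1ccccc1)C[C@H]2C(C)(C)[C@@H](Br)CC[C@]2(C)O[C@@](C)(C=C)CC/C=C(C)/CO | intermediate
10 | (E)-allylic chloride (C8–Cl), cyclisation precursor | O=S(=O)(c1ccccc1)C[C@H]2C(C)(C)[C@@H](Br)CC[C@]2(C)O[C@@](C)(C=C)CC/C=C(C)/CCl | intermediate
11 | 9-phenylsulfonyl E-oxecene (C9 epimers) | C=C[C@@]1(C)CC/C=C(C)/CC(S(=O)(=O)c3ccccc3)[C@H]2C(C)(C)[C@@H](Br)CC[C@]2(C)O1 | intermediate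
12 | (3R,10S,11S,14S)-E-oxecene | C=C[C@@]1(C)CC/C=C(C)/CC[C@H]2C(C)(C)[C@@H](Br)CC[C@]2(C)O1 | intermediate
13 | CNP0243863.1 | C=C[C@@]1(C)CC[C@@H]2O[C@@]2(C)CC[C@H]2C(C)(C)[C@@H](Br)CC[C@]2(C)O1 | target

**Total step count:** 8. **Longest linear sequence:** 8 steps (1 to 13); 7 enters at step 3.

**Steps most likely to fail**

Step 3. Proton loss from the C11 cation can outrun its capture by the hindered tertiary alcohol, and the two diastereomeric ethers may be hard to separate. The fallback replaces halide abstraction in the presence of a base by acid-catalysed alkylation with an imidate, whose leaving group is neutral and non-basic, in a non-polar medium. It sets out from 6, which is solvolysed with Ag2CO3 in aqueous acetone to the racemic tertiary alcohol F1. F1 is converted with Cl3CCN and catalytic DBU into the tertiary trichloroacetimidate F2. F2 is then coupled with excess 7 under catalytic BF3·OEt2 in cyclohexane/CH2Cl2 at −30 °C (the known alkylation of hindered alcohols by tertiary trichloroacetimidates), the diastereomers are separated as before, and the route is rejoined at 8.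

Step 6. Carbanion formation at C9 may be incomplete, and intermolecular alkylation or base attack on the allylic chloride may compete with ring closure. The fallback is a Tsuji–Trost macrocyclisation under neutral conditions with a doubly stabilised carbanion. It sets out from 8, which is deprotonated at C9 with LiN(i-Pr)2 and acylated with 2-(trimethylsilyl)ethyl chloroformate to the sulfonyl ester F3. SeO2/t-BuOOH then gives the allylic alcohol F4, and ClCO2CH3/pyridine gives the allylic methyl carbonate F5. Pd(PPh3)4 (catalytic, THF, high dilution, 60 °C) ionises the carbonate with zerovalent palladium; the methoxide set free deprotonates C9, and the soft carbanion attacks the allyl terminus C8 to give the macrocyclic sulfonyl ester F6. n-Bu4NF removes the silylethyl ester with loss of CO2, and the route is rejoined at 11.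

Step 8. Facial selectivity may be poor if the conformational bias of the oxecene opposes the chiral dioxirane. The fallback delivers oxygen to the face opposite to the one an electrophile attacks. It sets out from 12, which with N-bromosuccinimide in aqueous THF at 0 °C gives the bromohydrin F7 (Br on C6, water at the tertiary C7 from the other face). K2CO3 in MeOH then closes the oxirane with inversion at C6, and the route is rejoined at 13.

**Further compounds**
F1 | step 3 | racemic tertiary alcohol of ring A sulfone (C11–OH, C11 epimers) | O=S(=O)(c1ccccc1)C[C@H]1C(C)(C)[C@@H](Br)CCC1(C)O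
F2 | step 3 | its trichloroacetimidate | O=S(=O)(c1ccccc1)C[C@H]1C(C)(C)[C@@H](Br)CCC1(C)OC(=N)C(Cl)(Cl)Cl
F3 | step 6 | 2-(trimethylsilyl)ethyl C9-carboxylate of 8 (C9 epimers) | C[Si](C)(C)CCOC(=O)C(S(=O)(=O)c1ccccc1)[C@H]2C(C)(C)[C@@H](Br)CC[C@]2(C)O[C@@](C)(C=C)CCC=C(C)C
F4 | step 6 | its (E)-allylic alcohol (C8–OH) | C[Si](C)(C)CCOC(=O)C(S(=O)(=O)c1ccccc1)[C@H]2C(C)(C)[C@@H](Br)CC[C@]2(C)O[C@@](C)(C=C)CC/C=C(C)/CO
F5 | step 6 | its allylic methyl carbonate | C[Si](C)(C)CCOC(=O)C(S(=O)(=O)c1ccccc1)[C@H]2C(C)(C)[C@@H](Br)CC[C@]2(C)O[C@@](C)(C=C)CC/C=C(C)/COC(=O)OC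
F6 | step 6 | macrocyclic C9 sulfonyl ester (C9 epimers) | C=C[C@@]1(C)CC/C=C(C)/CC(C(=O)OCC[Si](C)(C)C)(S(=O)(=O)c3ccccc3)[C@H]2C(C)(C)[C@@H](Br)CC[C@]2(C)O1
F7 | step 8 | bromohydrin of 12 (C6–Br, C7–OH) | C=C[C@@]1(C)CC[C@@H](Br)[C@@](C)(O)CC[C@H]2C(C)(C)[C@@H](Br)CC[C@]2(C)O1
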